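**Retrosynthetic overview**
- Target ⇐ fluoride removal of two catechol TBS ethers from the (2S)-flavanone.
- C2–aryl bond and the only stereocentre ⇐ Rh/chiral-diene asymmetric 1,4-addition of a catechol-protected arylboronic acid to 8-(hydroxyprenyl)-7-methoxychromone.
- Chromone ⇐ one-pot Diels–Alder benzannulation / 6-endo oxa-Michael of a 2-substituted Brassard-type diene with penta-1,4-diyn-3-one; ring A and pyranone ring C form together from acyclic partners.
- Diene ⇐ methyl acetoacetate + isoprene monoxide (Pd 1,4-allylation installs the whole (E)-4-hydroxy-3-methylbut-2-enyl chain), O-methylation, silyl ketene acetal formation; diynone ⇐ ethynylmagnesium bromide + ethyl formate, then oxidation.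
- Ring order: A and C together (step 6); B is a bought arene (4-bromocatechol) attached in step 9.

Assumption: isoprene monoxide and the catalysts/ligands (Pd(PPh3)4, [RhCl(C2H4)2]2, (S,S)-Ph-bod*) are catalogue items; solvents and common reagents are not numbered.

**Route**

Step 1
Reactants: 1 methyl acetoacetate; 2 2-methyl-2-vinyloxirane (isoprene monoxide, racemic)
Product: 3 methyl 2-[(2E)-4-hydroxy-3-methylbut-2-en-1-yl]-3-oxobutanoate (racemic at C2)
Conditions: Pd(PPh3)4 (2 mol %), THF, 0 °C → rt, 1 in 1.5-fold excess; E isomer purified by chromatography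
Reagents that add atoms: none
Why: Tsuji–Trost allylic alkylation under neutral conditions, in which Pd(0) opens the vinyl epoxide to a zwitterionic π-allyl, its alkoxide deprotonates the β-keto ester and the soft enolate attacks the unsubstituted allyl terminus to give the 1,4-adduct as mainly the E-trisubstituted alkene (the racemic α-centre is destroyed in step 2).

Step 2
Reactants: 3 methyl 2-[(2E)-4-hydroxy-3-methylbut-2-en-1-yl]-3-oxobutanoate
Product: 4 methyl 2-[(2E)-4-hydroxy-3-methylbut-2-en-1-yl]-3-methoxybut-2-enoate (E/Z mixture at the enol ether, both usable)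
Conditions: HC(OMe)3 (3 equiv), MeOH, H2SO4 (cat.), rt → 50 °C; NaOMe quench; then K2CO3 (cat.), MeOH, rt
Reagents that add atoms: trimethyl orthoformate, COC(OC)OC
Why: acid-catalysed orthoformate O-methyl enol ether formation converts the α-alkyl acetoacetate into its β-methoxy enoate, while the primary alcohol is only reversibly masked and is returned by the methanol exchange and mild basic methanolysis.

Step 3
Reactants: 4 methyl 2-[(2E)-4-hydroxy-3-methylbut-2-en-1-yl]-3-methoxybut-2-enoate
Product: 5 [(1,3-dimethoxy-2-[(2E)-3-methyl-4-(trimethylsilyloxy)but-2-en-1-yl]buta-1,3-dien-1-yl)oxy]trimethylsilane (crude, used at once)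
Conditions: LDA (2.2 equiv), THF, −78 °C; TMSCl (2.5 equiv), −78 → 0 °C; pentane, filter, concentrate
Reagents that add atoms: chlorotrimethylsilane, C[Si](C)(C)Cl
Why: silyl ketene acetal formation by kinetic γ-deprotonation of the vinylogous ester (after O-lithiation of the alcohol) and O-silylation gives the 2-substituted Brassard-type diene, with the alcohol capped as its TMS ether in the same flask.

Step 4
Reactants: 6 ethynylmagnesium bromide (2.1 equiv); 7 ethyl formate
Product: 8 penta-1,4-diyn-3-ol
Conditions: THF, 0 °C → rt; cold 1 M HCl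
Reagents that add atoms: none
Why: double Grignard addition of the acetylide to the formate ester gives the symmetrical bis-propargylic secondary alcohol.

Step 5
Reactants: 8 penta-1,4-diyn-3-ol
Product: 9 penta-1,4-diyn-3-one (kept as a filtered CH2Cl2 solution, never concentrated)
Conditions: activated MnO2 (10 equiv), CH2Cl2, 0 °C → rt; filter through Celite
Reagents that add atoms: none
Why: MnO2 oxidation of an activated bis-propargylic alcohol gives the skipped diynone under neutral, non-aqueous conditions, so the sensitive ketone can be used directly in solution.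

Step 6
Reactants: 5 [(1,3-dimethoxy-2-[(2E)-3-methyl-4-(trimethylsilyloxy)but-2-en-1-yl]buta-1,3-dien-1-yl)oxy]trimethylsilane; 9 penta-1,4-diyn-3-one (2 equiv)
Product: 12 8-[(2E)-4-hydroxy-3-methylbut-2-en-1-yl]-7-methoxy-4H-chromen-4-one, via cyclohexa-1,4-diene ketal cycloadduct 10 (not isolated), via 2-hydroxyaryl ethynyl ketone 11 (not isolated)
Conditions: 5 added to 9, CH2Cl2, −20 °C → rt; then MeOH, K2CO3 (0.5 equiv), rt
Reagents that add atoms: none
Why: Proposed new method: the ketene-acetal diene adds to one ynone arm in a Diels–Alder reaction (nucleophilic CH2 terminus to the alkyne β-carbon, acetal carbon to the α-carbon, so the silyloxy carbon ends ortho to the acyl group, OMe para and the side chain between the two oxygens), methanolysis of the Si–O bonds collapses the ketal with loss of MeOH to the phenol, and the phenoxide closes 6-endo-dig onto the second ynone arm, so the benzene and pyranone rings arise in one flask; the closest known chemistry is the Brassard/Chan-diene–alkynone benzannulation to salicyl ketones and the base-mediated cyclisation of 2-hydroxyaryl ethynyl ketones to chromones (no stereocentre is formed).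

Step 7
Reactants: 13 4-bromobenzene-1,2-diol (4-bromocatechol)
Product: 14 4-bromo-1,2-bis(tert-butyldimethylsilyloxy)benzene
Conditions: TBSCl (2.3 equiv), imidazole (4 equiv), DMF, rt
Reagents that add atoms: tert-butyldimethylsilyl chloride, CC(C)(C)[Si](C)(C)Cl
Why: standard silylation of both phenols gives a catechol protection that fluoride removes later without touching the aryl methyl ether, the allylic alcohol or the flavanone.

Step 8
Reactants: 14 4-bromo-1,2-bis(tert-butyldimethylsilyloxy)benzene
Product: 15 [3,4-bis(tert-butyldimethylsilyloxy)phenyl]boronic acid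
Conditions: B(OiPr)3 (1.3 equiv), n-BuLi (1.1 equiv), THF/PhMe, −78 °C → rt; cold dilute HCl
Reagents that add atoms: triisopropyl borate, CC(C)OB(OC(C)C)OC(C)C; water, O
Why: bromine–lithium exchange with in situ borate trapping and mild hydrolysis gives the arylboronic acid, and no silyloxy group sits ortho to the lithiated carbon, so no retro-Brook shift can occur.

Step 9
Reactants: 12 8-[(2E)-4-hydroxy-3-methylbut-2-en-1-yl]-7-methoxy-4H-chromen-4-one; 15 [3,4-bis(tert-butyldimethylsilyloxy)phenyl]boronic acid (2.5 equiv)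
Product: 16 (2S)-2-[3,4-bis(tert-butyldimethylsilyloxy)phenyl]-8-[(2E)-4-hydroxy-3-methylbut-2-en-1-yl]-7-methoxy-2,3-dihydro-4H-chromen-4-one
Conditions: [RhCl(C2H4)2]2 (2.5 mol %), (S,S)-Ph-bod* (5.5 mol %), aq. KOH (10 mol %), 1,4-dioxane/H2O (10:1), 40 °C
Reagents that add atoms: none
Why: Hayashi–Miyaura Rh(I)/chiral-diene asymmetric 1,4-addition of an arylboronic acid to a chromone, in which the aryl–Rh species inserts C2=C3 on the face dictated by the C2-symmetric diene and water protonates the oxa-π-allyl, setting C2 as (S) (ligand antipode chosen by analogy with the one that gives (S)-3-arylcyclohexanones from cyclohex-2-enone, to be confirmed by CD and swapped for (R,R) if the sense is opposite).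

Step 10
Reactants: 16 (2S)-2-[3,4-bis(tert-butyldimethylsilyloxy)phenyl]-8-[(2E)-4-hydroxy-3-methylbut-2-en-1-yl]-7-methoxy-2,3-dihydro-4H-chromen-4-one
Product: 17 (2S)-2-(3,4-dihydroxyphenyl)-8-[(2E)-4-hydroxy-3-methylbut-2-en-1-yl]-7-methoxy-2,3-dihydro-4H-chromen-4-one (CNP0503781.1)
Conditions: KHF2 (2.5 equiv), MeOH, rt, under N2
Reagents that add atoms: none
Why: KHF2 in methanol cleaves phenolic TBS ethers at room temperature under slightly acidic conditions, so the base-labile (2S)-flavanone is neither ring-opened nor racemised and the E-allylic alcohol and the methyl ether are untouched.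

**Compound list**
1 | methyl acetoacetate | CC(=O)CC(=O)OC | starting material
2 | 2-methyl-2-vinyloxirane (isoprene monoxide, racemic) | CC1(C=C)CO1 | starting material
3 | methyl 2-[(2E)-4-hydroxy-3-methylbut-2-en-1-yl]-3-oxobutanoate (racemic) | COC(=O)C(C/C=C(\C)CO)C(C)=O | intermediate
4 | methyl 2-[(2E)-4-hydroxy-3-methylbut-2-en-1-yl]-3-methoxybut-2-enoate (enol ether E/Z mixture) | COC(=O)C(C/C=C(\C)CO)=C(C)OC | intermediate
5 | [(1,3-dimethoxy-2-[(2E)-3-methyl-4-(trimethylsilyloxy)but-2-en-1-yl]buta-1,3-dien-1-yl)oxy]trimethylsilane | C=C(OC)C(C/C=C(\C)CO[Si](C)(C)C)=C(OC)O[Si](C)(C)C | intermediate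
6 | ethynylmagnesium bromide | C#C[Mg]Br | starting material
7 | ethyl formate | CCOC=O | starting material
8 | penta-1,4-diyn-3-ol | C#CC(O)C#C | intermediate
9 | penta-1,4-diyn-3-one | C#CC(=O)C#C | intermediate
10 | 1-{4,6-dimethoxy-5-[(2E)-3-methyl-4-(trimethylsilyloxy)but-2-en-1-yl]-6-(trimethylsilyloxy)cyclohexa-1,4-dien-1-yl}prop-2-yn-1-one | COC1=C(C/C=C(\C)CO[Si](C)(C)C)C(OC)(O[Si](C)(C)C)C(C(=O)C#C)=CC1 | intermediate
11 | 1-{2-hydroxy-3-[(2E)-4-hydroxy-3-methylbut-2-en-1-yl]-4-methoxyphenyl}prop-2-yn-1-one | C#CC(=O)c1ccc(OC)c(C/C=C(\C)CO)c1O | intermediate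
12 | 8-[(2E)-4-hydroxy-3-methylbut-2-en-1-yl]-7-methoxy-4H-chromen-4-one | COc1ccc2c(c1C/C=C(\C)CO)OC=CC2=O | intermediate
13 | 4-bromobenzene-1,2-diol | Oc1ccc(Br)cc1O | starting material
14 | 4-bromo-1,2-bis(tert-butyldimethylsilyloxy)benzene | CC(C)(C)[Si](C)(C)Oc1ccc(Br)cc1O[Si](C)(C)C(C)(C)C | intermediate
15 | [3,4-bis(tert-butyldimethylsilyloxy)phenyl]boronic acid | CC(C)(C)[Si](C)(C)Oc1ccc(B(O)O)cc1O[Si](C)(C)C(C)(C)C | intermediate
16 | (2S)-2-[3,4-bis(tert-butyldimethylsilyloxy)phenyl]-8-[(2E)-4-hydroxy-3-methylbut-2-en-1-yl]-7-methoxy-2,3-dihydro-4H-chromen-4-one | COc1ccc2c(c1C/C=C(\C)CO)O[C@H](c1ccc(O[Si](C)(C)C(C)(C)C)c(O[Si](C)(C)C(C)(C)C)c1)CC2=O | intermediate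
17 | (2S)-2-(3,4-dihydroxyphenyl)-8-[(2E)-4-hydroxy-3-methylbut-2-en-1-yl]-7-methoxy-2,3-dihydro-4H-chromen-4-one | COc1ccc2c(c1C/C=C(\C)CO)O[C@H](c1ccc(O)c(O)c1)CC2=O | target

**Totals**
Total steps: 10. Longest linear sequence: 6 (steps 1, 2, 3, 6, 9, 10).

**Steps most likely to fail, with fallbacks**

Step 6 (cascade with the unstable skipped diynone; risks are double addition, polymerisation of 9 or the wrong ketal leaving group). The fallback sets out from 5 and comes back at 12. Diene 5 is combined with commercial but-3-yn-2-one (CH2Cl2, −20 °C → rt; then MeOH, cat. K2CO3). Through the cycloadduct 1-{4,6-dimethoxy-5-[(2E)-3-methyl-4-(trimethylsilyloxy)but-2-en-1-yl]-6-(trimethylsilyloxy)cyclohexa-1,4-dien-1-yl}ethan-1-one F1 this gives 1-{2-hydroxy-3-[(2E)-4-hydroxy-3-methylbut-2-en-1-yl]-4-methoxyphenyl}ethan-1-one F2. Heating with DMF dimethyl acetal (PhMe, 90 °C) gives the enaminone (2E)-3-(dimethylamino)-1-{2-hydroxy-3-[(2E)-4-hydroxy-3-methylbut-2-en-1-yl]-4-methoxyphenyl}prop-2-en-1-one F3, which closes to 12 with loss of dimethylamine on brief treatment with aq. HCl/CH2Cl2. The pyranone ring is then made in a separate classical operation, and steps 4 and 5 are not needed.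

Step 9 (electron-rich, 8-substituted chromone; yield, ee and sense of induction rest on analogy). The fallback sets out from 12 and comes back at 16. The addition is run with achiral [Rh(OH)(cod)]2 in dioxane/H2O to give the racemate, that is 16 together with its mirror image (2R)-2-[3,4-bis(tert-butyldimethylsilyloxy)phenyl]-8-[(2E)-4-hydroxy-3-methylbut-2-en-1-yl]-7-methoxy-2,3-dihydro-4H-chromen-4-one F4. The enantiomers are separated by preparative chiral SFC (amylose carbamate phase); F4 is re-racemised with catalytic DBU through the reversible retro-oxa-Michael opening and recycled.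

Step 1 (E/Z ratio and 1,4- versus 1,2-selectivity of the vinyl epoxide opening). The fallback sets out from 1 and comes back at 3. Compound 1 is C-alkylated with prenyl bromide (K2CO3, acetone) to methyl 2-(3-methylbut-2-en-1-yl)-3-oxobutanoate F5. Catalytic SeO2/t-BuOOH (CH2Cl2, rt) then oxidises only the E-methyl group of the prenyl unit (ene/[2,3]-sigmatropic mechanism) to give 3 with defined E geometry. Any over-oxidised enal methyl 2-[(2E)-3-methyl-4-oxobut-2-en-1-yl]-3-oxobutanoate F6 is reduced back to 3 with NaBH(OAc)3.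

**Further compounds**
F1 | step 6 | 1-{4,6-dimethoxy-5-[(2E)-3-methyl-4-(trimethylsilyloxy)but-2-en-1-yl]-6-(trimethylsilyloxy)cyclohexa-1,4-dien-1-yl}ethan-1-one | COC1=C(C/C=C(\C)CO[Si](C)(C)C)C(OC)(O[Si](C)(C)C)C(C(C)=O)=CC1
F2 | step 6 | 1-{2-hydroxy-3-[(2E)-4-hydroxy-3-methylbut-2-en-1-yl]-4-methoxyphenyl}ethan-1-one | CC(=O)c1ccc(OC)c(C/C=C(\C)CO)c1O
F3 | step 6 | (2E)-3-(dimethylamino)-1-{2-hydroxy-3-[(2E)-4-hydroxy-3-methylbut-2-en-1-yl]-4-methoxyphenyl}prop-2-en-1-one | CN(C)/C=C/C(=O)c1ccc(OC)c(C/C=C(\C)CO)c1O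
F4 | step 9 | (2R)-2-[3,4-bis(tert-butyldimethylsilyloxy)phenyl]-8-[(2E)-4-hydroxy-3-methylbut-2-en-1-yl]-7-methoxy-2,3-dihydro-4H-chromen-4-one | COc1ccc2c(c1C/C=C(\C)CO)O[C@@H](c1ccc(O[Si](C)(C)C(C)(C)C)c(O[Si](C)(C)C(C)(C)C)c1)CC2=O
F5 | step 1 | methyl 2-(3-methylbut-2-en-1-yl)-3-oxobutanoate | COC(=O)C(CC=C(C)C)C(C)=O
F6 | step 1 | methyl 2-[(2E)-3-methyl-4-oxobut-2-en-1-yl]-3-oxobutanoate | COC(=O)C(C/C=C(\C)C=O)C(C)=O
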